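Which way of adding the reagents leaves most target at 30 min, and how much does each flask hold?

all flasks: free catalyst 15 mol%
- cedar: starting material 0.30 M; second substrate 2 equiv; partner 1.5 equiv; run made earlier
- maple: starting material 0.30 M; second substrate 2 equiv; partner 2.1 equiv; run made earlier
- oak: starting material 0.30 M; second substrate 2 equiv; partner 3.3 equiv; run made earlier
- elm: starting material 0.45 M; second substrate 2 equiv; partner 1.5 equiv; run made earlier
- noon: starting material 0.30 M (fed, over 12 min); second substrate 2.00 equiv; partner 1.50 equiv; all else is in the flask from the start; the feed brings no volume worth counting; time 30 min
- dusk: starting material 0.30 M; second substrate 2.00 equiv; partner 1.50 equiv (in portions, 2, over 12 min); first portion at the start, last at 12 min; time 30 min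
- spring: starting material 0.30 M; second substrate 2.00 equiv; partner 1.50 equiv; everything together at the start; time 30 min
- winter: starting material 0.30 M; second substrate 2.00 equiv; partner 1.50 equiv (fed, over 12 min); all else is in the flask from the start; the feed brings no volume worth counting; time 30 min

- cedar (time / min: target / %, starting material / %): 8.00: 24.2, 70.8; 15.0: 21.9, 70.9; 25.0: 22.5, 72.9; 30.0: 22.1, 72.6
- maple (time / min: target / %, starting material / %): 3.00: 32.2, 57.3; 6.00: 32.8, 55.3; 15.0: 33.0, 54.1; 40.0: 37.2, 52.6
- oak (time / min: target / %, starting material / %): 3.00: 43.0, 35.0; 6.00: 43.9, 23.3; 15.0: 41.0, 15.4; 40.0: 41.7, 14.7
- elm (time / min: target / %, starting material / %): 3.00: 26.6, 65.9; 6.00: 28.2, 64.2; 15.0: 25.3, 66.3; 40.0: 27.3, 65.3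

(scatter of a reading: 1 percentage point)

- the flask with the highest amount of target, in percent of the starting material charged ("all alike" if they lie within 1.5 percentage points) (noon / dusk / spring / winter / all alike)
- final target, as a percentage of the starting material charged, in noon
- final target, as a percentage of the starting material charged, in dusk
- final target, as a percentage of the starting material charged, in spring
- final target, as a percentage of the starting material charged, in winter



Oak, with more partner, falls to 14.7% of starting material where cedar stops at 72.6%, so I treat partner as the limiting reagent and ask how it divides. If partner takes starting material and second substrate each in proportion to what stands in the flask, the ratio of the two rates integrates in closed form to one number, the selectivity factor S, which is how readily starting material is taken relative to second substrate. Here a and b are the fractions of starting material and second substrate left, and E and F are the equivalents of partner and second substrate charged: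

S = ln a / ln b, with b = 1 − (E − (1 − a)) / F

Cedar has a = 72.6% and b = 0.387, so S = 0.337. Maple reads 0.383, which is close, but elm reads 0.496. Elm has every charge more concentrated than cedar, and its S reads 1.47 times cedar's for a 1.50-fold concentration, so one number is not enough.

Spring repeats cedar's recipe, so I expect about 22.1%. Maple's readings move little after 3.00 min, so in noon I reckon with partner gone within that time, when 25.0% of the feed is in and the mean a is half of that:

target ≈ S × mean a × ln(1/b) = 4.00%

That is less than spring. Dosing partner keeps its concentration low, and although elm raised every charge at once, I take its reading as a hint of a lower S here, so I place dusk and winter between these two, with winter nearer noon.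

The forecast names spring, with noon 17%, dusk 21%, spring 22.5% and winter 19%, and argues that “Feeding starting material keeps it scarce against accumulating target”. The flasks give spring as the best, with noon 2.71%, dusk 17.3%, spring 21.9% and winter 11.4%.

    starting material + free catalyst ⇌ catalyst intermediate A (K = 2.02 M⁻¹, k = 11.9 M⁻¹ s⁻¹)
    partner + catalyst intermediate A → free catalyst + target (k = 0.161 M⁻¹ s⁻¹)
    second substrate + free catalyst ⇌ catalyst intermediate B (K = 0.690 M⁻¹, k = 0.270 M⁻¹ s⁻¹)
    partner + catalyst intermediate B → free catalyst + second product (k = 5.22 M⁻¹ s⁻¹)
    partner + target → over-reaction product (k = 0.00716 M⁻¹ s⁻¹)

From what is left, spring gives S = 0.348 and winter 0.155, about half. Removing partner's reaction with catalyst intermediate B shrinks the gap between spring and noon from 19 percentage points to 0.62 points, and removing the binding of second substrate to free catalyst shrinks it to 1.4 points, so these two steps together are part of the reason for that gap. Spring's own target stays low mainly because of the way back from catalyst intermediate A to starting material and free catalyst: without that way back, spring gives 80.4% in place of 21.9%.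

In the neighbour flask that is spring with 3.80 equiv of partner, a = b^S with S = 0.337 takes a low as b falls. Partner then covers both substrates with 0.800 equiv over, and if that excess goes onto target, I reckon about 20.0% of target. The flask holds 25.9% of target, 70.5% of over-reaction product, 3.35% of starting material and 0% of second substrate.

The data come from a simulation on assumed constants; the scatter is artificial.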